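Assumption: compounds 1, 5 and 16 are bought. The target 18 has no stereocentre, and the one stereogenic carbon met on the way (the spiro carbon of 13) is racemic and is destroyed in the step that creates it.

## The problem

Compound 18 is a depsidone. Ring A and ring B are tied together twice, by a diaryl ether oxygen (O5) and by an aryl ester (carbonyl C11 on ring A, oxygen O10 on ring B), which closes a seven-membered dioxepinone. The numbering used is that of 11H-dibenzo[b,e][1,4]dioxepin-11-one: C1 to C4, C4a and C11a on ring A; C5a, C6 to C9 and C9a on ring B. Ring A is pentasubstituted (1-methyl, 3-hydroxy, 4-formyl). Ring B is hexasubstituted, with four neighbouring oxygens at C9a, C5a, C6 and C7, a methyl at C9 and a 2,2-dimethyl-2,3-dihydropyran-4-one fused across C7–C8. There is no stereocentre, so no stereocentre can control another and every difficulty is one of position: which ring B oxygen is acylated and which arylated, and where the acyl and the formyl carbon enter. The aryl ester of the central ring is opened by hydroxide, alkoxides and amines, the ortho-hydroxy aldehyde is at risk under oxidants, hydrogenation and hot acid, the chromanone can open by retro-oxa-Michael reaction in base, and the catechol-like phenols of ring B oxidise easily. The enabling feature is the 1,2-relationship on both rings: C11 and O5 sit on the neighbouring carbons C11a and C4a of ring A, and O10 and O5 on the neighbouring carbons C9a and C5a of ring B. This is the connectivity of a 2,2'-dihydroxybenzophenone whose ketone carbon is bonded to C5a, so closing O5–C5a by oxidation and moving the acyl group from C5a to the oxygen on C9a makes the whole central ring from a precursor held together by one C–C bond.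

## Retrosynthesis

**18 to 17.** The C4–CHO bond is cut first. An aldehyde carried further back would have to survive a trivalent iodine oxidant, hydrogenolysis and hot sulfonic acid next to free phenols. Compound 17 lacks only this one carbon. Once the pyranone is in place ring B has no CH left, so the forward formylation must only choose between C4 and C2 of ring A, both ortho to the C3 hydroxyl.

**17 to 15 and 16.** The pyranone is removed by cutting C8–C(=O) and the bond from the C7 oxygen to the quaternary carbon, which returns triol 15 and the five-carbon acid 16. Putting the chromanone on ring B before the two rings are joined was rejected: on the free ring B phenol 9 the carbon between methyl and oxygen competes with a second, more reactive CH that is needed later for the aroyl group. In 15 the carbon C8 is the only CH of ring B. The forward step asks for acylation and not alkylation by 16, and for ring B to react before ring A.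

**15 to 14.** The three phenols are masked as benzyl ethers in 14. Benzyl is chosen because it comes off under neutral hydrogenolysis, which the lactone tolerates, and because an alkoxy group para to the ring B phenol is what the oxidation in the key step requires.

**14 to 12 via 13 (key disconnection).** The ether bond O5–C5a and the ester bond C11–O10 are cut together, and the bond C11–C5a is restored. This leads through the spiro dienedione 13 to the benzophenone 12. The neighbouring cut, an Ullmann ether synthesis followed by lactonisation, would need a ring B catechol whose two hydroxyls are told apart and would join two hindered rings through oxygen. In 12 the two rings are joined through a ketone, and the difference between the two oxygens follows from the structure: the oxygen already on ring B becomes O10, the ring A phenol becomes O5. The forward reaction must oxidise ring B and not ring A, attack the ipso carbon, and shift the acyl group to oxygen.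

**12 to 10 via 11.** The bond from the ketone carbon to ring B is cut to give the aryl ester 10; forward this is a photo-Fries rearrangement. A Friedel–Crafts acylation at this carbon, which lies between two oxygen substituents, would face a second free position and heavy crowding. In 10 the acyl group sits on the neighbouring oxygen, and the only free ortho carbon of that phenol is the right one, since the other ortho position carries methyl and the para position benzyloxy. The ring A ortho oxygen is carried as a methoxymethyl ether (11) so that the salicylate does not waste the light by proton transfer in the excited state; it is freed in the same operation.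

**10 to 4 and 9.** The ester bond is cut to the acid 4 and the phenol 9, two benzene derivatives of similar size, which is the convergent point of the route.

**4 to 1.** The acid 4 goes back through ester 3 and monobenzyl ether 2 to methyl orsellinate 1. The order of protection uses the difference between the free 4-hydroxyl and the hydrogen-bonded 2-hydroxyl.

**9 to 5.** The phenol oxygen of 9 is traced through formate 8 to the aldehyde 7 (aryl migration to oxygen), the formyl group of 7 to the dibenzyl ether 6, and 6 to 4-methylcatechol 5. Formylation para to an alkoxy group and ortho to methyl places the future O10 at the right carbon.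

## Roads not taken

**Alternative 1:** Ring A itself is cut, at the two bonds C1–C11a and C4–C4a, so that the ether oxygen is already in place in the aryloxy ynoate A1 (ring B chromanone bound through oxygen to a propiolate). Forward, A1 and the methoxy silyloxy diene A2 would undergo Diels–Alder addition; loss of the methoxy group and of the silyl group then gives the aromatic benzoate A3.
- Merits: no oxidant is needed, the ether oxygen is placed without ambiguity, and the polarised diene fixes the methyl and hydroxyl positions of ring A. In these respects the road is as good as the chosen one.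
- Weak points: the alkyne carbon of A1 that the diene must attack carries the aryloxy donor, so A1 is a push-pull alkyne and a poor dienophile. It would need temperatures at which A2 and the aryl ynol ether are not reliably stable.
- The hexasubstituted ring B, with four differently masked oxygens and the chromanone, has to be finished before the key step, which moves the hardest substitution problem to the start.
- After A3 there remain hydrolysis of a doubly ortho-substituted methyl ester, debenzylation, closure of the seven-membered lactone, cleavage of a methyl ether and the same C4 against C2 formylation as in the chosen plan.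
- The chosen plan sets against the cleaner ether formation a nine-step longest line from three simple aromatics, and a ring B that is substituted last, when only one carbon is open.

**Alternative 2:** Three bonds are cut at once: O5–C4a, C11–C11a and C11–O10. The pieces are the ring B catechol A4, the fluoro iodo benzaldehyde A5 and carbon monoxide A6. Forward, the more acidic phenoxide of A4 (para to the chromanone carbonyl) would displace the fluoride of A5, which is activated by the ortho formyl group. A zerovalent palladium catalyst with a wide-bite-angle diphosphine would then insert into the C–I bond, take up A6 and be trapped by the second phenol to give the dimethyl ether A7.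
- Merits: this is the most convergent road, and it is better than the chosen one in one respect: the formyl group arrives on A5 at a fixed position, so no late formylation has to choose between two carbons. The chosen plan can only set a steric argument and a fallback against this.
- Weak points: the assignment of ether and ester oxygen rests on an acidity difference in A4. An ortho-aryloxy phenoxide with a formyl-activated aryl group can also equilibrate by Smiles rearrangement in base, which would lead to the isomeric depsidone with the two oxygens exchanged.
- Oxidative addition would take place at an iodide flanked by methyl and aryloxy, and the acyl palladium would be captured by a phenol flanked by methyl. Both events are hindered and must close a seven-membered ring in the presence of a free aldehyde.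
- A4 is again a hexasubstituted ring that needs a long preparation, and two aryl methyl ethers must finally be cleaved next to the lactone; the one at C6 has no neighbouring carbonyl to help.
- In the chosen plan the two oxygens of ring B cannot be exchanged, because the acyl group is bonded to carbon C5a before either C–O bond forms.

**Alternative 3:** Ring B is cut at C9–C9a and C7–C8. Forward, the silyloxyfuran A8, which already carries ring A through the ether oxygen, would add to the alkyne of the ynone A9; opening of the oxygen bridge then gives the hexasubstituted phenol A10.
- Merits: all six substituents of ring B are fixed in one step, including the acyl carbon next to the methyl group. That is more certain than the Friedel–Crafts annulation of the chosen plan, which sets against it that C8 is the only free carbon of ring B when it is acylated. A10 also has the C9a hydroxyl free for lactonisation and the enone and silyl ether ready for the pyranone.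
- Weak points: A8 is a 3-alkoxy-4-aryloxy-2-silyloxyfuran that must be built from a butenolide over several steps and is sensitive to moisture.
- Silyloxyfurans and ynones also combine by vinylogous Mukaiyama–Michael addition without ring closure, and A9 is a cross-conjugated ketone that polymerises readily.
- After A10 the route still needs lactonisation with a hindered methyl ester, desilylation and oxa-Michael closure, two deprotections and the formylation, so it is clearly longer than the chosen plan.

Key step: step 9

## Route

Step 1
Reactants: 1 methyl 2,4-dihydroxy-6-methylbenzoate (methyl orsellinate)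
Product: 2 methyl 4-(benzyloxy)-2-hydroxy-6-methylbenzoate
Conditions: BnBr (1.05 equiv), K2CO3, acetone, reflux
Reagents that add atoms: benzyl bromide, BrCc1ccccc1
Why: Williamson ether synthesis; the 2-hydroxyl is held in a hydrogen bond to the ester carbonyl and is much less nucleophilic, so one equivalent of halide should alkylate the 4-hydroxyl alone.

Step 2
Reactants: 2 methyl 4-(benzyloxy)-2-hydroxy-6-methylbenzoate
Product: 3 methyl 4-(benzyloxy)-2-(methoxymethoxy)-6-methylbenzoate
Conditions: NaH, MOMCl, DMF, 0 °C to rt
Reagents that add atoms: chloromethyl methyl ether, COCCl
Why: O-alkylation of the sodium phenoxide with a reactive alpha-chloro ether (acetal protection); full deprotonation overcomes the hydrogen bond that makes this phenol sluggish under milder bases.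

Step 3
Reactants: 3 methyl 4-(benzyloxy)-2-(methoxymethoxy)-6-methylbenzoate
Product: 4 4-(benzyloxy)-2-(methoxymethoxy)-6-methylbenzoic acid
Conditions: KOH, DMSO–H2O, 80 °C; then dil. HCl, 0 °C, to pH 4
Reagents that add atoms: potassium hydroxide, [K+].[OH-]
Why: Saponification; the doubly ortho-substituted benzoate needs hot hydroxide in a dipolar solvent, which the benzyl ether and the acetal tolerate, and a brief cold acidification to pH 4 should leave the acetal intact.

Step 4
Reactants: 5 4-methylbenzene-1,2-diol (4-methylcatechol)
Product: 6 1,2-bis(benzyloxy)-4-methylbenzene
Conditions: BnBr (2.2 equiv), K2CO3, DMF, 60 °C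
Reagents that add atoms: benzyl bromide, BrCc1ccccc1
Why: Twofold Williamson ether synthesis of a catechol; both phenols are free and unhindered.

Step 5
Reactants: 6 1,2-bis(benzyloxy)-4-methylbenzene
Product: 7 4,5-bis(benzyloxy)-2-methylbenzaldehyde
Conditions: POCl3, DMF, 0 °C to 80 °C; then aq. NaOAc
Reagents that add atoms: N,N-dimethylformamide, CN(C)C=O; water, O
Why: Vilsmeier–Haack formylation; the carbon para to one benzyloxy group and ortho to the methyl group is the most activated and least hindered of the three free positions, as known for 3,4-dialkoxytoluenes, and benzyl ethers are stable to the chloroiminium salt.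

Step 6
Reactants: 7 4,5-bis(benzyloxy)-2-methylbenzaldehyde
Product: 9 4,5-bis(benzyloxy)-2-methylphenol, via aryl formate 8 (not isolated)
Conditions: mCPBA, CH2Cl2, rt; then K2CO3 (cat.), MeOH, rt
Reagents that add atoms: 3-chloroperoxybenzoic acid, OOC(=O)c1cccc(Cl)c1
Why: Baeyer–Villiger oxidation of an electron-rich benzaldehyde (Dakin-type); the aryl group, which has an alkoxy group para to the formyl carbon, migrates in preference to hydride, and the formate 8 is methanolysed in the same flask.

Step 7
Reactants: 4 4-(benzyloxy)-2-(methoxymethoxy)-6-methylbenzoic acid; 9 4,5-bis(benzyloxy)-2-methylphenol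
Product: 10 4,5-bis(benzyloxy)-2-methylphenyl 4-(benzyloxy)-2-(methoxymethoxy)-6-methylbenzoate
Conditions: DCC, DMAP (cat.), CH2Cl2, rt
Reagents that add atoms: none
Why: Steglich esterification, the standard way to depside-type aryl esters of 2,6-disubstituted benzoic acids; the acylpyridinium intermediate is reactive enough for a phenol with one ortho substituent, and nothing in either partner is sensitive to the carbodiimide.

Step 8
Reactants: 10 4,5-bis(benzyloxy)-2-methylphenyl 4-(benzyloxy)-2-(methoxymethoxy)-6-methylbenzoate
Product: 12 [4-(benzyloxy)-2-hydroxy-6-methylphenyl][2,3-bis(benzyloxy)-6-hydroxy-5-methylphenyl]methanone, via MOM-protected benzophenone 11 (not isolated)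
Conditions: hν (300 nm), degassed MeCN, rt; then HCl (aq.), MeOH–THF, 45 °C
Reagents that add atoms: none
Why: Photo-Fries rearrangement: homolysis of the aryl ester C–O bond and recombination of the caged acyl and phenoxyl radicals at the only open ortho carbon (the other ortho carbon bears methyl, the para carbon benzyloxy) give the ortho-hydroxy ketone 11, which is protected from further photochemistry by its hydrogen-bonded ketone. The methoxymethyl ether keeps the salicylate chromophore of 10 from excited-state proton transfer and is then removed by acid-catalysed acetal exchange with methanol, which leaves the benzyl ethers untouched.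

Step 9
Reactants: 12 [4-(benzyloxy)-2-hydroxy-6-methylphenyl][2,3-bis(benzyloxy)-6-hydroxy-5-methylphenyl]methanone
Product: 14 3,6,7-tris(benzyloxy)-1,9-dimethyl-11H-dibenzo[b,e][1,4]dioxepin-11-one, via spiro grisadienedione 13 (not isolated)
Conditions: PhI(OAc)2 (1.05 equiv), (CF3)2CHOH, 0 °C to rt; then PhMe, 100 °C
Reagents that add atoms: none
Why: The trivalent iodine reagent exchanges an acetate for the ring B phenol (the 6-hydroxyl, the only phenol with an alkoxy group para to it), and loss of iodobenzene gives a phenoxonium ion with its charge ortho and para to that oxygen, kept free of outside nucleophiles by the ionising, non-nucleophilic solvent. The ring A phenol adds to the ortho carbon that bears the ketone, a 5-exo-trig closure that gives the spiro benzofuran-3-one 13; this is an oxidative dearomatising spirocyclisation of an ortho-hydroxybenzophenone, the ortho counterpart of the griseofulvin-type phenol coupling. In 13 the spiro carbon lies between two carbonyl groups and cannot enolise, so on heating the aroyl group leaves carbon for the neighbouring dienone oxygen (a 1,3-acyl shift, direct or by addition of that oxygen to the furanone carbonyl and fragmentation), ring B becomes aromatic again, and the known grisadienedione-to-depsidone rearrangement is complete. The seven-membered lactone is thus closed by a two-atom ring expansion of the five-membered ring and not by a direct medium-ring cyclisation. The spiro carbon of 13 is the only stereocentre; it forms as a racemate and is destroyed in the shift, so no stereocontrol is needed. Chemoselectivity should follow from ring B being the easier phenol to oxidise, the ring A phenol being a ketone-conjugated resorcinol ether without a para donor. Site selectivity follows from the tether, which reaches only the ipso carbon among the three electrophilic positions and so excludes xanthone formation at the neighbouring benzyloxy-bearing carbon. The direction of the shift is fixed because only one neighbour of the spiro carbon carries a carbonyl oxygen, the other being a benzyl enol ether.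

Step 10
Reactants: 14 3,6,7-tris(benzyloxy)-1,9-dimethyl-11H-dibenzo[b,e][1,4]dioxepin-11-one
Product: 15 3,6,7-trihydroxy-1,9-dimethyl-11H-dibenzo[b,e][1,4]dioxepin-11-one
Conditions: H2 (1 atm), Pd/C (10%), EtOAc–THF, rt
Reagents that add atoms: none
Why: Hydrogenolysis of aryl benzyl ethers under neutral conditions; the aryl ester lactone and the diaryl ether are inert, and the catechol product is handled under inert gas.

Step 11
Reactants: 15 3,6,7-trihydroxy-1,9-dimethyl-11H-dibenzo[b,e][1,4]dioxepin-11-one; 16 3-methylbut-2-enoic acid
Product: 17 3,6-dihydroxy-1,9-dimethyl-11H-dibenzo[b,e][1,4]dioxepin-11-one bearing a 2,2-dimethyl-2,3-dihydro-4H-pyran-4-one ring fused at C7–C8 (ring oxygen on C7, ketone carbon on C8)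
Conditions: P2O5, CH3SO3H, 60 °C
Reagents that add atoms: none
Why: Friedel–Crafts acylation by the mixed anhydride of 16 at C8, the only CH of ring B (ortho to the C7 hydroxyl and para to O5), followed by oxa-Michael addition of the C7 hydroxyl to the enone, the usual one-flask route to 2,2-dimethylchroman-4-ones. Ring A should be held back because its hydroxyl is para to the lactone carbonyl, which is hydrogen-bonded or protonated in this medium, so that ring A behaves as a vinylogous acid.

Step 12
Reactants: 17 the chromanone-fused depsidone of step 11
Product: 18 CNP0271978.0, the 4-formyl derivative of 17 (formyl on ring A between the C3 hydroxyl and the ether oxygen O5)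
Conditions: Cl2CHOMe, TiCl4, CH2Cl2, 0 °C; then aq. HCl
Reagents that add atoms: dichloromethyl methyl ether, COC(Cl)Cl; water, O
Why: Rieche formylation; ring B is fully substituted, and the titanium phenoxide at C3 directs the electrophile to its ortho carbons. C4 lies between two oxygen substituents, of which the ether aryl group is tied back in the seven-membered ring, and is less hindered than C2 next to the methyl group, in line with the formylation of orsellinates between their oxygens. Aqueous work-up hydrolyses the alpha-chloro ether to the aldehyde.

## Compound list

1 | methyl 2,4-dihydroxy-6-methylbenzoate (methyl orsellinate) | COC(=O)c1c(C)cc(O)cc1O | starting material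
2 | methyl 4-(benzyloxy)-2-hydroxy-6-methylbenzoate | COC(=O)c1c(C)cc(OCc2ccccc2)cc1O | intermediate
3 | methyl 4-(benzyloxy)-2-(methoxymethoxy)-6-methylbenzoate | COCOc1cc(OCc2ccccc2)cc(C)c1C(=O)OC | intermediate
4 | 4-(benzyloxy)-2-(methoxymethoxy)-6-methylbenzoic acid | COCOc1cc(OCc2ccccc2)cc(C)c1C(=O)O | intermediate
5 | 4-methylbenzene-1,2-diol (4-methylcatechol) | Cc1ccc(O)c(O)c1 | starting material
6 | 1,2-bis(benzyloxy)-4-methylbenzene | Cc1ccc(OCc2ccccc2)c(OCc2ccccc2)c1 | intermediate
7 | 4,5-bis(benzyloxy)-2-methylbenzaldehyde | Cc1cc(OCc2ccccc2)c(OCc2ccccc2)cc1C=O | intermediate
8 | 4,5-bis(benzyloxy)-2-methylphenyl formate (not isolated) | Cc1cc(OCc2ccccc2)c(OCc2ccccc2)cc1OC=O | intermediate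
9 | 4,5-bis(benzyloxy)-2-methylphenol | Cc1cc(OCc2ccccc2)c(OCc2ccccc2)cc1O | intermediate
10 | 4,5-bis(benzyloxy)-2-methylphenyl 4-(benzyloxy)-2-(methoxymethoxy)-6-methylbenzoate | COCOc1cc(OCc2ccccc2)cc(C)c1C(=O)Oc1cc(OCc2ccccc2)c(OCc2ccccc2)cc1C | intermediate
11 | [4-(benzyloxy)-2-(methoxymethoxy)-6-methylphenyl][2,3-bis(benzyloxy)-6-hydroxy-5-methylphenyl]methanone (not isolated) | COCOc1cc(OCc2ccccc2)cc(C)c1C(=O)c1c(O)c(C)cc(OCc2ccccc2)c1OCc1ccccc1 | intermediate
12 | [4-(benzyloxy)-2-hydroxy-6-methylphenyl][2,3-bis(benzyloxy)-6-hydroxy-5-methylphenyl]methanone | Cc1cc(OCc2ccccc2)cc(O)c1C(=O)c1c(O)c(C)cc(OCc2ccccc2)c1OCc1ccccc1 | intermediate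
13 | racemic 5',6,6'-tris(benzyloxy)-3',4-dimethyl-3H-spiro[1-benzofuran-2,1'-cyclohexa-3',5'-diene]-2',3-dione (not isolated) | Cc1cc(OCc2ccccc2)cc2OC3(C(=O)c12)C(=O)C(C)=CC(OCc1ccccc1)=C3OCc1ccccc1 | intermediate
14 | 3,6,7-tris(benzyloxy)-1,9-dimethyl-11H-dibenzo[b,e][1,4]dioxepin-11-one | Cc1cc(OCc2ccccc2)cc2c1C(=O)Oc1c(C)cc(OCc3ccccc3)c(OCc3ccccc3)c1O2 | intermediate
15 | 3,6,7-trihydroxy-1,9-dimethyl-11H-dibenzo[b,e][1,4]dioxepin-11-one | Cc1cc(O)cc2c1C(=O)Oc1c(C)cc(O)c(O)c1O2 | intermediate
16 | 3-methylbut-2-enoic acid | CC(C)=CC(O)=O | starting material
17 | 3,6-dihydroxy-1,9-dimethyl-11H-dibenzo[b,e][1,4]dioxepin-11-one with a 2,2-dimethyl-2,3-dihydro-4H-pyran-4-one ring fused at C7–C8 (ring oxygen on C7, ketone carbon on C8) | Cc1cc(O)cc2c1C(=O)Oc1c(C)c3c(c(O)c1O2)OC(C)(C)CC3=O | intermediate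
18 | CNP0271978.0, the 4-formyl derivative of 17 | Cc1cc(O)c(C=O)c2c1C(=O)Oc1c(C)c3c(c(O)c1O2)OC(C)(C)CC3=O | target

## Step count and risks

Total: 12 steps. Longest linear sequence: 9 steps (steps 1–3 and 7–12 from 1, or steps 4–6 and 7–12 from 5).

The least certain steps, in route order:

**Step 8 (photo-Fries rearrangement).** The radical pair may escape the solvent cage and return phenol 9, recombination at a carbon flanked by an oxygen substituent may be inefficient, and long irradiation may start to cleave benzyl ethers photochemically. The fallback replaces light by a bromine-directed anionic acyl transfer. It sets out from phenol 9 and acid 4. Bromination of 9 (NBS, MeCN, 0 °C) at the only free carbon ortho to the hydroxyl should give 3,4-bis(benzyloxy)-2-bromo-6-methylphenol F1. Acylation of F1 with the acid chloride of 4 (made with 1-chloro-N,N,2-trimethylprop-1-en-1-amine; pyridine, DMAP, CH2Cl2) should give 3,4-bis(benzyloxy)-2-bromo-6-methylphenyl 4-(benzyloxy)-2-(methoxymethoxy)-6-methylbenzoate F2. Bromine–lithium exchange on F2 (n-BuLi, THF, −78 °C) then lets the aryllithium take the neighbouring ester acyl group from oxygen to carbon. The fallback comes back to the route at 11, which is deprotected as in step 8.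

**Step 9 (key step).** The para benzyloxy group may be lost oxidatively, leading to a quinone. The phenoxonium ion may also be intercepted by acetate before the hindered, hydrogen-bonded ring A phenol closes. The spiro intermediate may be opened by the solvent at the furanone carbonyl and stall short of lactonisation. The fallback forms the ether bond by copper chemistry on a depside. It sets out from 9 and 4 through the bromo ester F2 described above. Acid methanolysis of the acetal (HCl, MeOH–THF, 45 °C) should give 3,4-bis(benzyloxy)-2-bromo-6-methylphenyl 4-(benzyloxy)-2-hydroxy-6-methylbenzoate F3. Intramolecular Ullmann etherification of F3 (CuI, picolinic acid, K3PO4, DMSO, 90 °C) would close the seven-membered ring between the ring A phenol and the brominated carbon. The fallback comes back at 14.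

**Step 11 (chromanone annulation).** The acid 16 may react through its tertiary cation, so that ring B is alkylated and lactonised to a 4,4-dimethyl dihydrocoumarin in place of the acylation. Ring A may be attacked as well, and the lactone may suffer acyl exchange in hot acid. The fallback separates C-acylation from ring closure. It sets out from 15. Ortho-acetylation (AcOH, BF3·OEt2, 80 °C) should give 8-acetyl-3,6,7-trihydroxy-1,9-dimethyl-11H-dibenzo[b,e][1,4]dioxepin-11-one F4. Kabbe condensation of F4 with acetone (catalytic pyrrolidine, MeOH, rt) would build the 2,2-dimethylpyranone by aldol condensation and oxa-Michael addition. The fallback comes back at 17.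

**Step 12 (formylation).** Site selectivity between C4 and C2 of ring A may be poor, since both are ortho to the same phenol and differ only in their second neighbour. The fallback introduces the aldehyde where only one position is open. It sets out from 12, in which the ring A phenol has a single free ortho carbon and the ring B phenol has none.
- Magnesium-mediated ortho-formylation (MgCl2, Et3N, paraformaldehyde, MeCN, reflux) should give 6-(benzyloxy)-3-[2,3-bis(benzyloxy)-6-hydroxy-5-methylbenzoyl]-2-hydroxy-4-methylbenzaldehyde F5.
- The conditions of step 9 would take F5 through racemic 5',6,6'-tris(benzyloxy)-3',4-dimethyl-2',3-dioxo-3H-spiro[1-benzofuran-2,1'-cyclohexa-3',5'-diene]-7-carbaldehyde F6 to 3,6,7-tris(benzyloxy)-1,9-dimethyl-11-oxo-11H-dibenzo[b,e][1,4]dioxepine-4-carbaldehyde F7.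
- Debenzylation that spares the aldehyde (BCl3, pentamethylbenzene, CH2Cl2, −78 °C) should give 3,6,7-trihydroxy-1,9-dimethyl-11-oxo-11H-dibenzo[b,e][1,4]dioxepine-4-carbaldehyde F8.
- Annulation of F8 with 16 under the conditions of step 11 comes back to the route at 18.

## Further compounds

F1 | step 8 | 3,4-bis(benzyloxy)-2-bromo-6-methylphenol | Cc1cc(OCc2ccccc2)c(OCc2ccccc2)c(Br)c1O
F2 | step 8 | 3,4-bis(benzyloxy)-2-bromo-6-methylphenyl 4-(benzyloxy)-2-(methoxymethoxy)-6-methylbenzoate | COCOc1cc(OCc2ccccc2)cc(C)c1C(=O)Oc1c(C)cc(OCc2ccccc2)c(OCc2ccccc2)c1Br
F3 | step 9 | 3,4-bis(benzyloxy)-2-bromo-6-methylphenyl 4-(benzyloxy)-2-hydroxy-6-methylbenzoate | Cc1cc(OCc2ccccc2)cc(O)c1C(=O)Oc1c(C)cc(OCc2ccccc2)c(OCc2ccccc2)c1Br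
F4 | step 11 | 8-acetyl-3,6,7-trihydroxy-1,9-dimethyl-11H-dibenzo[b,e][1,4]dioxepin-11-one | Cc1cc(O)cc2c1C(=O)Oc1c(C)c(C(C)=O)c(O)c(O)c1O2
F5 | step 12 | 6-(benzyloxy)-3-[2,3-bis(benzyloxy)-6-hydroxy-5-methylbenzoyl]-2-hydroxy-4-methylbenzaldehyde | Cc1cc(OCc2ccccc2)c(C=O)c(O)c1C(=O)c1c(O)c(C)cc(OCc2ccccc2)c1OCc1ccccc1
F6 | step 12 | racemic 5',6,6'-tris(benzyloxy)-3',4-dimethyl-2',3-dioxo-3H-spiro[1-benzofuran-2,1'-cyclohexa-3',5'-diene]-7-carbaldehyde | Cc1cc(OCc2ccccc2)c(C=O)c2OC3(C(=O)c12)C(=O)C(C)=CC(OCc1ccccc1)=C3OCc1ccccc1
F7 | step 12 | 3,6,7-tris(benzyloxy)-1,9-dimethyl-11-oxo-11H-dibenzo[b,e][1,4]dioxepine-4-carbaldehyde | Cc1cc(OCc2ccccc2)c(C=O)c2c1C(=O)Oc1c(C)cc(OCc3ccccc3)c(OCc3ccccc3)c1O2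
F8 | step 12 | 3,6,7-trihydroxy-1,9-dimethyl-11-oxo-11H-dibenzo[b,e][1,4]dioxepine-4-carbaldehyde | Cc1cc(O)c(C=O)c2c1C(=O)Oc1c(C)cc(O)c(O)c1O2
A1 | alternative 1 | methyl 3-{[6-(benzyloxy)-8-methoxy-2,2,5-trimethyl-4-oxo-3,4-dihydro-2H-chromen-7-yl]oxy}prop-2-ynoate | COC(=O)C#COc1c(OCc2ccccc2)c(C)c2C(=O)CC(C)(C)Oc2c1OC
A2 | alternative 1 | {[(3E)-4-methoxypenta-1,3-dien-2-yl]oxy}trimethylsilane | CO/C(C)=C/C(=C)O[Si](C)(C)C
A3 | alternative 1 | methyl 2-{[6-(benzyloxy)-8-methoxy-2,2,5-trimethyl-4-oxo-3,4-dihydro-2H-chromen-7-yl]oxy}-4-hydroxy-6-methylbenzoate | COC(=O)c1c(C)cc(O)cc1Oc1c(OCc2ccccc2)c(C)c2C(=O)CC(C)(C)Oc2c1OC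
A4 | alternative 2 | 6,7-dihydroxy-8-methoxy-2,2,5-trimethyl-2,3-dihydro-4H-chromen-4-one | COc1c(O)c(O)c(C)c2C(=O)CC(C)(C)Oc12
A5 | alternative 2 | 2-fluoro-3-iodo-6-methoxy-4-methylbenzaldehyde | Cc1cc(OC)c(C=O)c(F)c1I
A6 | alternative 2 | carbon monoxide | [C-]#[O+]
A7 | alternative 2 | dimethyl ether of the target (methoxy at C3 and C6) | Cc1cc(OC)c(C=O)c2c1C(=O)Oc1c(C)c3c(c(OC)c1O2)OC(C)(C)CC3=O
A8 | alternative 3 | methyl 4-(benzyloxy)-2-[(5-{[tert-butyl(dimethyl)silyl]oxy}-4-methoxyfuran-3-yl)oxy]-6-methylbenzoate | COC(=O)c1c(C)cc(OCc2ccccc2)cc1Oc1coc(O[Si](C)(C)C(C)(C)C)c1OC
A9 | alternative 3 | 6-methylhept-5-en-2-yn-4-one | CC#CC(=O)C=C(C)C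
A10 | alternative 3 | methyl 4-(benzyloxy)-2-[3-{[tert-butyl(dimethyl)silyl]oxy}-6-hydroxy-2-methoxy-5-methyl-4-(3-methylbut-2-enoyl)phenoxy]-6-methylbenzoate | COC(=O)c1c(C)cc(OCc2ccccc2)cc1Oc1c(O)c(C)c(C(=O)C=C(C)C)c(O[Si](C)(C)C(C)(C)C)c1OC
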